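**Retrosynthetic overview**
1. Target 23 ⇐ acetylation and allylic oxidation of a diepoxy triol ⇐ two reagent-controlled Sharpless epoxidations (D-(−)-DET at the C6=C7 allylic alcohol, L-(+)-DET at the tetrasubstituted exocyclic allylic alcohol) on an achiral ten-membered trienone.
2. The E-configured exocyclic allylic alcohol ⇐ SmI2 opening of a vinyl oxirane made from an isopropenyl-substituted cross-conjugated dienone.
3. Ten-membered ring ⇐ four-carbon ring expansion: intramolecular vinyllithium addition to a 6,6-disubstituted cyclohexa-2,4-dienone, then cleavage of the ring-fusion bond of the alkoxide (retro-aldol).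
4. Dienone ⇐ methyl 2-methoxybenzoate by Birch reductive alkylation with (2Z)-2,5-diiodopent-2-ene, bis-allylic oxidation and isopropenyl addition with 1,3-carbonyl transposition; the benzene ring supplies C1, C6–C10 and the ester carbon becomes the CH2OAc carbon on C6.
5. Ring order: benzene ring (dearomatized, ring A) → ring B closed and the shared bond cleaved in the same operation (cyclodecane) → the two oxiranes last.

Assumption and numbering: the SMILES is taken as written (Z-enone; ring oxirane R,R; spiro oxirane S,S). Target atoms are numbered C1 (C=O), C2 (C–CH3), C3 (=CH), C4, C5 (CH2), C6 (oxirane C bearing CH2OAc), C7 (oxirane CH), C8 (CH2), C9 (spiro C), C10 (CH2), C11 (exocyclic oxirane C).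

**Route**

Step 1
Reactants: 1 2,3-dihydrofuran
Product: 5 (3Z)-4-iodopent-3-en-1-ol, via 5-lithio-2,3-dihydrofuran 2 (not isolated), via lithium methyl(4,5-dihydrofuran-2-yl)cuprate 3 (not isolated), via alkenylcopper lithium alkoxide 4 (not isolated)
Conditions: t-BuLi, THF, −78 to 0 °C; MeCu (from MeLi + CuBr·SMe2), Et2O/Me2S, −78 to 20 °C; I2, −78 °C
Reagents that add atoms: methyllithium [Li]C; iodine II
Why: Kocienski 1,2-metallate rearrangement of an α-alkoxyalkenyl cuprate: methyl migrates from copper to the metallated carbon with inversion and ring opening, so the C–Cu bond (then C–I, by stereoretentive iodinolysis) lies cis to the hydroxyethyl chain, giving the Z-vinyl iodide that becomes the Z-enone.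

Step 2
Reactants: 5 (3Z)-4-iodopent-3-en-1-ol
Product: 6 (2Z)-2,5-diiodopent-2-ene
Conditions: I2, PPh3, imidazole, CH2Cl2, 0 °C
Reagents that add atoms: iodine II
Why: Appel-type iodination of the primary alcohol (SN2 on the alkoxyphosphonium ion) leaves the vinyl iodide geometry untouched.

Step 3
Reactants: 7 methyl 2-methoxybenzoate; 6 (2Z)-2,5-diiodopent-2-ene
Product: 9 methyl 1-[(3Z)-4-iodopent-3-en-1-yl]-2-methoxycyclohexa-2,5-diene-1-carboxylate, via potassium ester dienolate 8 (not isolated)
Conditions: K, NH3(l)/THF, t-BuOH (1 equiv), −78 °C; piperylene; then 6, −78 to −33 °C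
Reagents that add atoms: none
Why: Birch reductive alkylation (Schultz variant): reduction of the benzoate with C-4 protonation gives dienolate 8, which is C-alkylated at the former ipso carbon by the primary iodide after the excess metal has been destroyed (so the vinyl iodide survives); the quaternary stereocentre is racemic and is erased in step 6.

Step 4
Reactants: 9 methyl 1-[(3Z)-4-iodopent-3-en-1-yl]-2-methoxycyclohexa-2,5-diene-1-carboxylate
Product: 10 methyl 1-[(3Z)-4-iodopent-3-en-1-yl]-2-methoxy-4-oxocyclohexa-2,5-diene-1-carboxylate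
Conditions: pyridinium dichromate (C5H5NH)2Cr2O7, t-BuOOH, Celite, benzene, 20 °C
Reagents that add atoms: tert-butyl hydroperoxide CC(C)(C)OO
Why: Chromium-mediated allylic oxidation (Schultz conditions for Birch products) of the doubly allylic CH2, the only strongly activated C–H position, gives the cross-conjugated 3-methoxy-2,5-cyclohexadienone; no stereocentre is set.

Step 5
Reactants: 10 methyl 1-[(3Z)-4-iodopent-3-en-1-yl]-2-methoxy-4-oxocyclohexa-2,5-diene-1-carboxylate
Product: 12 methyl 1-[(3Z)-4-iodopent-3-en-1-yl]-2-oxo-4-(prop-1-en-2-yl)cyclohexa-3,5-diene-1-carboxylate, via tertiary dienyl carbinol 11 (not isolated)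
Conditions: CH2=C(CH3)MgBr, THF, −78 to 0 °C; then 1 M HCl (aq.), THF, 0 °C
Reagents that add atoms: isopropenylmagnesium bromide C=C(C)[Mg]Br; water O
Why: Grignard 1,2-addition to the vinylogous-ester carbonyl, then acid ionisation of carbinol 11 and capture of the methoxy-stabilised cation by water (Stork–Danheiser-type 1,3-carbonyl transposition, the Schultz route to 2,4-cyclohexadienones) places the ketone next to the quaternary carbon and the isopropenyl group on the β-carbon; no new stereocentre.

Step 6
Reactants: 12 methyl 1-[(3Z)-4-iodopent-3-en-1-yl]-2-oxo-4-(prop-1-en-2-yl)cyclohexa-3,5-diene-1-carboxylate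
Product: 16 methyl (1E,4E,7Z)-7-methyl-6-oxo-4-(prop-1-en-2-yl)cyclodeca-1,4,7-triene-1-carboxylate, via vinyllithium 13 (not isolated), via bicyclic lithium alkoxide 14 (not isolated), via macrocyclic lithium trienolate 15 (not isolated)
Conditions: t-BuLi (2.1 equiv), THF/Et2O, −90 to −30 °C; AcOH, −78 °C; then DBU (cat.), CH2Cl2, 20 °C
Reagents that add atoms: none
Why: Proposed new method: iodine–lithium exchange (faster than carbonyl attack at −90 °C, as in Cooke-type anionic cyclisations) gives Z-vinyllithium 13, which adds 1,2 to the only ketone through a six-membered transition state to give cis-fused alkoxide 14; its ring-fusion bond leads to an ester- and diene-stabilised carbanion, so retro-aldol (retro-allylation) cleavage to the ten-membered trienolate 15 should be strongly downhill, and protonation followed by DBU equilibration should funnel the tautomers to 16, the isomer with both carbonyl groups conjugated and all ring alkenes cis-cycloalkenes; the closest known reaction types are halogen–lithium exchange-initiated cyclisation onto ketones and alkoxide-driven retro-aldol ring expansion, and every earlier stereocentre is destroyed here.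

Step 7
Reactants: 16 methyl (1E,4E,7Z)-7-methyl-6-oxo-4-(prop-1-en-2-yl)cyclodeca-1,4,7-triene-1-carboxylate
Product: 17 methyl (1E,4E,7Z)-7-methyl-4-(2-methyloxiran-2-yl)-6-oxocyclodeca-1,4,7-triene-1-carboxylate
Conditions: mCPBA, NaHCO3, CH2Cl2, 0 °C
Reagents that add atoms: 3-chloroperoxybenzoic acid OOC(=O)c1cccc(Cl)c1
Why: Prilezhaev epoxidation: the isopropenyl double bond (γ,δ to the ketone) is the only alkene not directly deactivated by a carbonyl group, so it reacts selectively; the racemic oxirane stereocentre is removed in step 8.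

Step 8
Reactants: 17 methyl (1E,4E,7Z)-7-methyl-4-(2-methyloxiran-2-yl)-6-oxocyclodeca-1,4,7-triene-1-carboxylate
Product: 18 methyl (1E,4E,7Z)-4-(1-hydroxypropan-2-ylidene)-7-methyl-6-oxocyclodeca-1,7-diene-1-carboxylate
Conditions: SmI2 (2.5 equiv), THF/MeOH, −78 °C
Reagents that add atoms: none
Why: SmI2 reduction of a γ,δ-epoxy-α,β-unsaturated ketone (Molander vinyl-oxirane opening): the ketyl opens the C–O bond at the γ-carbon, a second electron gives the samarium dienolate and methanol protonates its α-carbon (C10), giving the β,γ-unsaturated ketone; by analogy with the E-selectivity of the lower-substituted cases, the anti vinyl-oxirane conformer should place CH2OH anti to C10 and cis to C8.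

Step 9
Reactants: 18 methyl (1E,4E,7Z)-4-(1-hydroxypropan-2-ylidene)-7-methyl-6-oxocyclodeca-1,7-diene-1-carboxylate
Product: 19 methyl (2S,3S,5E,9Z)-2-(hydroxymethyl)-2,10-dimethyl-11-oxo-1-oxaspiro[2.9]dodeca-5,9-diene-6-carboxylate
Conditions: Ti(OiPr)4, L-(+)-diethyl tartrate, t-BuOOH, 4 Å MS, CH2Cl2, −20 °C
Reagents that add atoms: tert-butyl hydroperoxide CC(C)(C)OO
Why: Sharpless asymmetric epoxidation of the tetrasubstituted E-allylic alcohol: L-(+)-DET makes the carbinol-bearing oxirane carbon (C11) S and, by syn addition to the E-alkene, the spiro carbon (C9) S; the enone and enoate are inert to the titanium peroxide.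

Step 10
Reactants: 19 methyl (2S,3S,5E,9Z)-2-(hydroxymethyl)-2,10-dimethyl-11-oxo-1-oxaspiro[2.9]dodeca-5,9-diene-6-carboxylate
Product: 20 (2S,3S,5E,9Z)-2,6-bis(hydroxymethyl)-2,10-dimethyl-1-oxaspiro[2.9]dodeca-5,9-dien-11-ol (both carbinol epimers)
Conditions: DIBAL-H (i-Bu2AlH, 5 equiv), CH2Cl2, −78 °C; Rochelle salt
Reagents that add atoms: none
Why: DIBAL-H 1,2-reduction turns the enoate into the allylic alcohol needed for the second directed epoxidation and unavoidably reduces the ketone to a carbinol (both epimers, re-oxidised in step 12); at −78 °C the tetrasubstituted oxirane should survive.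

Step 11
Reactants: 20 (2S,3S,5E,9Z)-2,6-bis(hydroxymethyl)-2,10-dimethyl-1-oxaspiro[2.9]dodeca-5,9-dien-11-ol
Product: 21 diepoxy triol (20 with the ring allylic alcohol alkene converted into the oxirane of 23; both carbinol epimers)
Conditions: Ti(OiPr)4, D-(−)-diethyl tartrate, t-BuOOH, 4 Å MS, CH2Cl2, −20 °C
Reagents that add atoms: tert-butyl hydroperoxide CC(C)(C)OO
Why: Second Sharpless asymmetric epoxidation: only the C6=C7 primary allylic alcohol is a fast substrate (the spiro-epoxy alcohol has no alkene and the secondary carbinol has a Z-substituted, slow alkene), and D-(−)-DET gives the 6R,7R oxirane by syn addition to the E-alkene under reagent control.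

Step 12
Reactants: 21 diepoxy triol
Product: 22 diepoxy keto diol (23 without its two acetyl groups)
Conditions: MnO2, CH2Cl2, 20 °C
Reagents that add atoms: none
Why: MnO2 oxidises only the allylic secondary alcohol (both primary alcohols are now non-allylic epoxy alcohols), restoring the Z-enone and converging the two carbinol epimers.

Step 13
Reactants: 22 diepoxy keto diol
Product: 23 CNP0185847.4 (target)
Conditions: Ac2O, pyridine, DMAP (cat.), CH2Cl2, 0 °C
Reagents that add atoms: acetic anhydride CC(=O)OC(C)=O
Why: DMAP-catalysed acylation of both primary alcohols under mild base that should not open the β,γ-epoxy ketone gives the target, whose four stereocentres were set in steps 9 and 11.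

**Compound list**
1 | 2,3-dihydrofuran | C1CC=CO1 | starting material
2 | 5-lithio-2,3-dihydrofuran | [Li]C1=CCCO1 | intermediate
3 | lithium methyl(4,5-dihydrofuran-2-yl)cuprate | [Li+].C[Cu-]C1=CCCO1 | intermediate
4 | (Z)-alkenylcopper lithium alkoxide (copper cis to the oxidoethyl chain) | [Li+].[O-]CC/C=C(/C)[Cu] | intermediate
5 | (3Z)-4-iodopent-3-en-1-ol | OCC/C=C(/C)I | intermediate
6 | (2Z)-2,5-diiodopent-2-ene | ICC/C=C(/C)I | intermediate
7 | methyl 2-methoxybenzoate | COC(=O)c1ccccc1OC | starting material
8 | potassium dienolate of methyl 2-methoxy-1,4-dihydrobenzoate | [K+].[O-]C(OC)=C1C(OC)=CCC=C1 | intermediate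
9 | methyl 1-[(3Z)-4-iodopent-3-en-1-yl]-2-methoxycyclohexa-2,5-diene-1-carboxylate (racemic) | COC(=O)C1(CC/C=C(/C)I)C=CCC=C1OC | intermediate
10 | methyl 1-[(3Z)-4-iodopent-3-en-1-yl]-2-methoxy-4-oxocyclohexa-2,5-diene-1-carboxylate (racemic) | COC(=O)C1(CC/C=C(/C)I)C=CC(=O)C=C1OC | intermediate
11 | methyl 4-hydroxy-1-[(3Z)-4-iodopent-3-en-1-yl]-2-methoxy-4-(prop-1-en-2-yl)cyclohexa-2,5-diene-1-carboxylate | COC(=O)C1(CC/C=C(/C)I)C=CC(O)(C(C)=C)C=C1OC | intermediate
12 | methyl 1-[(3Z)-4-iodopent-3-en-1-yl]-2-oxo-4-(prop-1-en-2-yl)cyclohexa-3,5-diene-1-carboxylate (racemic) | COC(=O)C1(CC/C=C(/C)I)C=CC(C(C)=C)=CC1=O | intermediate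
13 | vinyllithium from 12 (Li in place of I, Z retained) | COC(=O)C1(CC/C=C(/C)[Li])C=CC(C(C)=C)=CC1=O | intermediate
14 | cis-fused bicyclic lithium alkoxide | [Li+].COC(=O)C12CCC=C(C)C1([O-])C=C(C(C)=C)C=C2 | intermediate
15 | ten-membered lithium trienolate (ester-enolate resonance form) | [Li+].COC([O-])=C1CC/C=C(/C)C(=O)C=C(C(C)=C)C=C1 | intermediate
16 | methyl (1E,4E,7Z)-7-methyl-6-oxo-4-(prop-1-en-2-yl)cyclodeca-1,4,7-triene-1-carboxylate | COC(=O)/C1=C/C/C(C(C)=C)=C\C(=O)/C(C)=C\CC1 | intermediate
17 | methyl (1E,4E,7Z)-7-methyl-4-(2-methyloxiran-2-yl)-6-oxocyclodeca-1,4,7-triene-1-carboxylate (racemic) | COC(=O)/C1=C/C/C(C2(C)CO2)=C\C(=O)/C(C)=C\CC1 | intermediate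
18 | methyl (1E,4E,7Z)-4-(1-hydroxypropan-2-ylidene)-7-methyl-6-oxocyclodeca-1,7-diene-1-carboxylate | COC(=O)/C1=C/C/C(=C(/C)CO)CC(=O)/C(C)=C\CC1 | intermediate
19 | methyl (2S,3S,5E,9Z)-2-(hydroxymethyl)-2,10-dimethyl-11-oxo-1-oxaspiro[2.9]dodeca-5,9-diene-6-carboxylate | COC(=O)/C1=C/C[C@@]2(CC(=O)/C(C)=C\CC1)O[C@@]2(C)CO | intermediate
20 | (2S,3S,5E,9Z)-2,6-bis(hydroxymethyl)-2,10-dimethyl-1-oxaspiro[2.9]dodeca-5,9-dien-11-ol (both C-11 epimers) | OC/C1=C/C[C@@]2(CC(O)/C(C)=C\CC1)O[C@@]2(C)CO | intermediate
21 | diepoxy triol: target skeleton with OH in place of the ketone and of both acetoxy groups, oxirane carbons configured as in 23 (both carbinol epimers) | OC[C@]12CC/C=C(/C)C(O)C[C@]3(C[C@H]1O2)O[C@@]3(C)CO | intermediate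
22 | diepoxy keto diol: (2Z,6R,7R,9S,11S)-diepoxy enone of 23 with two free CH2OH groups | OC[C@]12CC/C=C(/C)C(=O)C[C@]3(C[C@H]1O2)O[C@@]3(C)CO | intermediate
23 | CNP0185847.4, the (2Z,6R,7R,9S,11S)-diepoxy enone diacetate (numbering above) | CC(=O)OC[C@]12CC/C=C(/C)C(=O)C[C@]3(C[C@H]1O2)O[C@@]3(C)COC(C)=O | target

**Step count and risks**

Total steps: 13. Longest linear sequence: 13 (1 to 23); 11 from methyl 2-methoxybenzoate 7.

The three steps most likely to fail:

Step 5. The Grignard addition to the weakly electrophilic vinylogous-ester carbonyl may be sluggish, and the cross-conjugated 2,4-dienone 12 may dimerise. The fallback sets out from 10. The enol ether is hydrolysed (aq. HCl, THF) to the vinylogous acid methyl 4-hydroxy-1-[(3Z)-4-iodopent-3-en-1-yl]-2-oxocyclohexa-3,5-diene-1-carboxylate F1. The less hindered enol oxygen is sulfonylated (Tf2O, 2,6-lutidine, −78 °C) to give the dienone triflate F2. Addition–elimination with (CH2=C(CH3))2CuLi at −78 °C, which the vinyl iodide should tolerate, then installs the isopropenyl group and the route is rejoined at 12.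

Step 6. t-BuLi may attack the ketone before exchange, the trienolate 15 may add transannularly to the new enone, and protonation may give tautomer mixtures. The fallback sets out from 12. Ring B is closed under neutral Nozaki–Hiyama–Kishi conditions (CrCl2, NiCl2 cat., DMSO/THF) and the cis-fused carbinol methyl 8a-hydroxy-8-methyl-2-(prop-1-en-2-yl)-6,8a-dihydronaphthalene-4a(5H)-carboxylate F3 is isolated. It is then fragmented thermally (toluene, 140 °C, sealed tube) by a retro-ene reaction that passes the hydroxyl hydrogen to C8 while the ring-fusion bond breaks. No free enolate is formed, and the route is rejoined at 16.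

Step 8. The E geometry of the tetrasubstituted alkene rests on analogy with less substituted vinyl oxiranes, and SmI2 may also reduce the second enone. The fallback sets out from 16 and bypasses 17. Copper-catalysed 1,6-conjugate borylation (B2pin2, CuCl, NaOtBu, MeOH, THF) should add boron to the terminal CH2 of the planar s-trans dienone. Protonation of the dienolate at C10 then gives the allylboronate methyl (1E,4E,7Z)-7-methyl-6-oxo-4-[1-(4,4,5,5-tetramethyl-1,3,2-dioxaborolan-2-yl)propan-2-ylidene]cyclodeca-1,7-diene-1-carboxylate F4. Oxidation with NaBO3·4H2O returns to the route at 18.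

**Further compounds**
F1 | step 5 | methyl 4-hydroxy-1-[(3Z)-4-iodopent-3-en-1-yl]-2-oxocyclohexa-3,5-diene-1-carboxylate | COC(=O)C1(CC/C=C(/C)I)C=CC(O)=CC1=O
F2 | step 5 | methyl 1-[(3Z)-4-iodopent-3-en-1-yl]-2-oxo-4-(trifluoromethylsulfonyloxy)cyclohexa-3,5-diene-1-carboxylate | COC(=O)C1(CC/C=C(/C)I)C=CC(OS(=O)(=O)C(F)(F)F)=CC1=O
F3 | step 6 | methyl 8a-hydroxy-8-methyl-2-(prop-1-en-2-yl)-6,8a-dihydronaphthalene-4a(5H)-carboxylate (cis-fused, racemic) | COC(=O)C12CCC=C(C)C1(O)C=C(C(C)=C)C=C2
F4 | step 8 | methyl (1E,4E,7Z)-7-methyl-6-oxo-4-[1-(4,4,5,5-tetramethyl-1,3,2-dioxaborolan-2-yl)propan-2-ylidene]cyclodeca-1,7-diene-1-carboxylate | COC(=O)/C1=C/C/C(=C(/C)CB2OC(C)(C)C(C)(C)O2)CC(=O)/C(C)=C\CC1
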